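Its constants were set for the occasion; the flask was simulated.

Take a stirred vessel, charge free catalyst, hold the gas phase above it, feed in the substrate, and run it at three temperatures.

| flask | substrate | gas phase | free catalyst | temperature | time |
|---|---|---|---|---|---|
| ash | 1.0 mM (fed, over 12 s) | 0.096 mM (held) | 13 µM | 25 °C | 6.0 min |
| larch | 1.0 mM (fed, over 12 s) | 0.096 mM (held) | 13 µM | 35 °C | 6.0 min |
| elm | 1.0 mM (fed, over 12 s) | 0.096 mM (held) | 13 µM | 45 °C | 6.0 min |

    gas phase ⇌ dissolved gas, rate k1*(csat - [dissolved gas]) (k1 = 0.59 /s, csat = 0.096 mM)
    2 free catalyst → spent catalyst (k2 = 550 /M/s, Ea2 = 47.0 kJ/mol)
    substrate + dissolved gas → uncatalysed product (k3 = 53 /M/s, Ea3 = 38.0 kJ/mol)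
    substrate + dissolved gas + free catalyst → free catalyst + target (k4 = 3.4 × 10⁶ /M²/s, Ea4 = 16.0 kJ/mol)
    (constants at 25 °C)

- a doubled species enters its step squared and goes two at a time
- at the start none of the gas is dissolved
- at 25 °C the constants are as listed, elsewhere as the activation energies make them

- which of these there is most of at the end, counted by the substrate in it, ash (substrate / uncatalysed product / target)
- which of these there is most of at the end, counted by the substrate in it, larch (substrate / uncatalysed product / target)
- which of these there is most of at the end, counted by the substrate in it, elm (substrate / uncatalysed product / target)
- amount of the one of these that there is most of at the end, in percent of the substrate charged, ash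
- amount of the one of these that there is most of at the end, in percent of the substrate charged, larch
- amount of the one of these that there is most of at the end, in percent of the substrate charged, elm

Watch one number: the crossover catalyst level C×, the rate constant of the uncatalysed step divided by that of the catalysed step, 15.6 µM at 25 °C. Both steps consume substrate and dissolved gas, so target and uncatalysed product form in the ratio [free catalyst]/C×, this flask's selectivity factor. Above C× the catalysed step leads; below it the uncatalysed step leads. Warming lifts C× to 20.8 µM in larch and 27.2 µM in elm. The charge of 13 µM starts below the crossing in each flask, and the second-order loss takes free catalyst down from there. So expect uncatalysed product on top in ash, larch and elm, with a larger lead as C× climbs.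

Now climb the ladder for ash. Gas crosses in 1.69 s, and its transfer constant is larger than the 0.0972 /s with which the full charge draws on it, so take dissolved gas as standing near 0.096 mM. The feed ends at 12 s, sooner than the catalyst's half-life τ of 69.9 s, so treat the substrate as charged at once. Next comes the lifetime of the substrate by the uncatalysed step alone, 197 s, longer than τ, so expect the catalyst to fade on the shorter clock. By 6.0 min, second-order loss leaves 16.3 % of the free catalyst, and its time average is 4.59 µM. Counting early and late minutes alike, that gives an estimated target-to-uncatalysed ratio of 0.294. Integrating both steps with dissolved gas at 0.096 mM and the substrate charged at once gives an estimate of 9.34 % of the substrate left, so I commit to 70.0 % uncatalysed product in ash.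

The forecast names uncatalysed product in each flask, at 65 % for ash, below my figure, then 78 % for larch and 86 % for elm, saying “the uncatalysed product wins at all three temperatures”.

The flasks give uncatalysed product on top at 64.8 % in ash, 78.2 % in larch and 86.5 % in elm, so my ash figure stands 5.2 percentage points high, with target at 24.1 %. Between 3.00 min and 6.00 min, ash made target and uncatalysed product in the ratio 0.184, while [free catalyst]/C× went from 0.233 to 0.136. Run larch at 50 °C instead: C× reaches 31.0 µM, the starting ratio is 0.420, and uncatalysed product ends at 89.2 %.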